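**Retrosynthetic overview**
1. Target ⇐ oxepane closed last by C3‑OH → C16 triflate etherification; C11 butanoate by acylation; C15 by hydroboration of a C14 isopropenyl; C11 by ketone reduction.
2. Cyclohexane ⇐ exo‑face Diels–Alder of a bicyclic (Z)‑2‑ethoxy‑1‑methyl diene (C1=C10–C11(OEt)=C12HMe) with methyl vinyl ketone, setting C1, C12 and C14 (C10 on hydrolysis).
3. Key step: the (E)‑oxonene and the THF are not made by RCM or macrocyclisation but together, by a Rh‑carbenoid oxonium‑ylide/[2,3]‑sigmatropic three‑atom ring expansion of a 6‑isopropenyl tetrahydropyran diazoketone.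
4. Tetrahydropyran ⇐ Pd(II) alkoxycarbonylative cyclisation of a (3S,6S)‑dienol made from (S)‑linalool (from geraniol), where C3 is chiral‑pool‑derived and C6 is a sacrificial stereocentre that relays into C2.
5. Ring order: tetrahydropyran → oxonene + THF (one step) → cyclohexane → oxepane.

Assumption: the SMILES is taken literally, i.e. 6E and (1S,2S,3S,9S,10R,11R,12R,14S,15R); asbestinin numbering is used (ether O bridges C2/C9; oxepane O links C3/C16; cyclohexane = C1, C10–C14).

---

**Step 1**
Reactants: 1 geraniol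
Product: 2 (2S,3S)‑2,3‑epoxygeraniol
Conditions: Ti(OiPr)4 (5 mol %), L‑(+)‑DET, t‑BuOOH, 4 Å MS, CH2Cl2, −20 °C
Reagents that add atoms: tert‑butyl hydroperoxide, CC(C)(C)OO
Why: Sharpless asymmetric epoxidation; the L‑tartrate catalyst sets 3S, and this C3–O bond becomes the C3–O bond of the target.

**Step 2**
Reactants: 2
Product: 3 (2R,3S)‑2‑(iodomethyl)‑3‑methyl‑3‑(4‑methylpent‑3‑enyl)oxirane
Conditions: PPh3, I2, imidazole, CH2Cl2, 0 °C
Reagents that add atoms: iodine, II
Why: Appel‑type iodination of the primary alcohol; the epoxide and its stereocentres are untouched (the 2R label is only a CIP priority change).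

**Step 3**
Reactants: 3
Product: 4 (S)‑linalool [(3S)‑3,7‑dimethylocta‑1,6‑dien‑3‑ol]
Conditions: Zn dust, EtOH, 70 °C
Reagents that add atoms: none
Why: Zinc‑mediated reductive β‑elimination opens the epoxide to the transposed tertiary allylic alcohol; the C3–O bond is not broken, so 3S is retained.

**Step 4**
Reactants: 4
Product: 5 (S)‑linalool TBS ether
Conditions: TBSOTf, 2,6‑lutidine, CH2Cl2, −78 → 0 °C
Reagents that add atoms: TBSOTf, CC(C)(C)[Si](C)(C)OS(=O)(=O)C(F)(F)F
Why: Silylation of the tertiary alcohol; it must be masked for the epoxidation (no linalool‑oxide formation) and for the later carbenoid step.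

**Step 5**
Reactants: 5
Product: 6 (3S,6S)‑6,7‑epoxide: tert‑butyl{[(3S)‑5‑[(2S)‑3,3‑dimethyloxiran‑2‑yl]‑3‑methylpent‑1‑en‑3‑yl]oxy}dimethylsilane
Conditions: L‑fructose‑derived (ent‑)Shi ketone (30 mol %), Oxone, K2CO3, Bu4NHSO4, MeCN/DMM–aq. buffer (pH ≈ 10.5), 0 °C
Reagents that add atoms: Oxone (KHSO5), OOS(=O)(=O)[O-].[K+]
Why: Shi asymmetric epoxidation; the chiral dioxirane epoxidises only the trisubstituted alkene, and the ent‑ketone gives 6S by reagent control (the D‑fructose ketone gives 6R).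

**Step 6**
Reactants: 6
Product: 7 (3S,6S)‑6‑(TBSO)‑2,6‑dimethylocta‑1,7‑dien‑3‑ol
Conditions: Et2Al(TMP) (from LiTMP + Et2AlCl), toluene, 0 °C
Reagents that add atoms: none
Why: Yamamoto epoxide → allylic alcohol isomerisation; a methyl proton is removed and the tertiary C–O bond opens, so the carbinol C–O bond and its S configuration are retained and the isopropenyl group is revealed.

**Step 7**
Reactants: 7
Product: 8 methyl 2‑[(2S,3S,6S)‑3‑(TBSO)‑3‑methyl‑6‑(prop‑1‑en‑2‑yl)oxan‑2‑yl]acetate
Conditions: PdCl2 (10 mol %), CuCl2 (3 equiv), NaOAc, CO (1 atm), MeOH, rt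
Reagents that add atoms: carbon monoxide, [C-]#[O+]; methanol, CO
Why: Semmelhack intramolecular alkoxypalladation/methoxycarbonylation (6‑exo); in the chair transition state the isopropenyl, the new CH2[Pd] and the C3 methyl are equatorial (OTBS axial), giving the 2,6‑cis ring and hence 2S with C1 cis to the C3 oxygen.

**Step 8**
Reactants: 8
Product: 9 2‑[(2S,3S,6S)‑3‑(TBSO)‑3‑methyl‑6‑(prop‑1‑en‑2‑yl)oxan‑2‑yl]acetic acid
Conditions: LiOH, THF/MeOH/H2O, rt
Reagents that add atoms: lithium hydroxide/water, [Li+].[OH-] / O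
Why: Ester saponification; no stereocentre is affected.

**Step 9**
Reactants: 9
Product: 10 1‑diazo‑3‑[(2S,3S,6S)‑3‑(TBSO)‑3‑methyl‑6‑(prop‑1‑en‑2‑yl)oxan‑2‑yl]propan‑2‑one
Conditions: i‑BuOCOCl, Et3N, Et2O, −20 °C; then CH2N2, Et2O, 0 °C
Reagents that add atoms: diazomethane, C=[N+]=[N-]
Why: Acylation of diazomethane by the mixed anhydride (Arndt–Eistert‑type diazoketone synthesis); the diazo carbon becomes C9.

**Step 10 (key step)**
Reactants: 10
Product: 11 (1S,2S,5E,8S)‑2‑(TBSO)‑2,6‑dimethyl‑11‑oxabicyclo[6.2.1]undec‑5‑en‑9‑one (asbestinin C2 S, C3 S, C9 S, 6E; C10 ketone)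
Conditions: Rh2(O2CCPh3)4 (2 mol %), CH2Cl2, reflux, slow addition of 10; minor Z isomer removed by chromatography
Reagents that add atoms: none
Why: Rh(II)‑carbenoid formation, five‑membered oxonium ylide formation on the ring oxygen and [2,3]‑sigmatropic rearrangement through the isopropenyl group (6 → 9 ring expansion) form C8–C9 and O–C9 at once; C9 is fixed by the bridged topology, the C6 stereocentre is consumed, and the bulky Rh(II) triphenylacetate is the catalyst type that favours the E‑alkene (Cu(hfacac)2 favours Z).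

**Step 11**
Reactants: 11
Product: 12 (1S,2S,5E,8S)‑2‑(TBSO)‑2,6‑dimethyl‑11‑oxabicyclo[6.2.1]undeca‑5,9‑dien‑9‑yl triflate (C10–OTf, C1=C10)
Conditions: NaHMDS, PhNTf2, THF, −78 °C
Reagents that add atoms: N‑phenyl‑bis(trifluoromethanesulfonimide), O=S(=O)(N(c1ccccc1)S(=O)(=O)C(F)(F)F)C(F)(F)F
Why: Kinetic enolisation/O‑triflation; only the C1 methylene can enolise (the C9 bridgehead enolate is prohibitively strained).

**Step 12 (side branch)**
Reactants: 13 allyl ethyl ether
Product: 14 (Z)‑1‑ethoxyprop‑1‑ene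
Conditions: t‑BuOK, DMSO, rt; distil
Reagents that add atoms: none
Why: Base‑mediated allyl → propenyl ether isomerisation, which is cis‑selective through the chelated oxyallyl anion.

**Step 13**
Reactants: 12; 14
Product: 15 tert‑butyl{[(1S,2S,5E,8S)‑9‑[(1Z)‑1‑ethoxyprop‑1‑en‑1‑yl]‑2,6‑dimethyl‑11‑oxabicyclo[6.2.1]undeca‑5,9‑dien‑2‑yl]oxy}dimethylsilane (diene C1=C10–C11(OEt)=C12H–CH3)
Conditions: 14, t‑BuLi, THF, −78 → 0 °C; ZnCl2; then 12, Pd(PPh3)4 (5 mol %), THF, rt
Reagents that add atoms: none besides 14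
Why: α‑Lithiation of the cis enol ether (as for dihydropyran), transmetalation and Negishi coupling with the vinyl triflate, all with retention, so the methyl ends up cis to OEt, i.e. "outside" on the diene.

**Step 14**
Reactants: 15; 16 methyl vinyl ketone
Product: 17 tricyclic enol ether methyl ketone (1S,2S,3S,9S,12R,14R,6E): cyclohexene (C10=C11–OEt) fused at C1–C10 to the oxabicycle, 12‑Me cis to the C1–C2 bond, 14‑acetyl trans to it, 3‑OTBS
Conditions: 16 (5 equiv), BHT, toluene, 70 °C; then K2CO3, MeOH, rt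
Reagents that add atoms: none besides 16
Why: Normal‑demand Diels–Alder followed by α‑epimerisation. The ethoxy group directs the "para" regiochemistry (C12–C13, C1–C14). Addition occurs on the exo face, anti to the six‑carbon bridge, which sets C1. Suprafacial addition places the outside methyl cis to C2 (12R). K2CO3 equilibrates the endo/exo mixture to the acetyl trans to C2.

**Step 15**
Reactants: 17
Product: 18 the 14‑isopropenyl enol ether (1S,2S,3S,9S,12R,14R,6E)
Conditions: Ph3PCH3Br, KOtBu, THF/toluene, 0 °C → rt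
Reagents that add atoms: methyltriphenylphosphonium bromide (as Ph3P=CH2), C[P+](c1ccccc1)(c1ccccc1)c1ccccc1.[Br-]
Why: Wittig methylenation of the methyl ketone; C11 is still masked as the enol ether, and C14 is already at its thermodynamic configuration.

**Step 16**
Reactants: 18
Product: 19 cis‑fused C11 ketone (1S,2S,3S,9S,10R,12R,14R,6E) with 14‑isopropenyl and 3‑OTBS
Conditions: 1 M aq. HCl, THF, 0 °C, short reaction time
Reagents that add atoms: water, O
Why: Enol ether hydrolysis; protonation at C10 is forced onto the endo face because the cyclohexane can only be cis‑fused to the bridged THF (H10 cis to H1), and mild acid leaves the C12 α‑methyl centre and the 3‑OTBS intact.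

**Step 17**
Reactants: 19
Product: 20 11‑alcohol (1S,2S,3S,9S,10S,11R,12R,14R,6E), OH cis to the 12‑Me and to the C10–C9 bond
Conditions: L‑Selectride, THF, −78 °C; NaOH/H2O2 work‑up
Reagents that add atoms: none
Why: Hindered hydride reduction from the convex face, anti to both C9 and the C12 methyl, gives the 11R alcohol (the C10 label changes from R to S only through CIP priorities).

**Step 18**
Reactants: 20
Product: 21 3,11‑diol (1S,2S,3S,9S,10S,11R,12R,14R,6E)
Conditions: TBAF, THF, 50 °C
Reagents that add atoms: none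
Why: Fluoride desilylation of the tertiary TBS ether, done before the ester is present and under non‑acidic conditions to avoid transannular etherification onto the C6=C7 alkene.

**Step 19**
Reactants: 21
Product: 22 11‑butanoate, 3‑OH (1S,2S,3S,9S,10R,11R,12R,14R,6E)
Conditions: butyric anhydride, Et3N, DMAP, CH2Cl2, rt
Reagents that add atoms: butyric anhydride, CCCC(=O)OC(=O)CCC
Why: DMAP‑catalysed acylation, selective for the secondary C11‑OH over the tertiary C3‑OH.

**Step 20**
Reactants: 22
Product: 23 16‑hydroxy compound (1S,2S,3S,9S,10R,11R,12R,14S,15R,6E): C14–CH(CH3)CH2OH, 3‑OH, 11‑butanoate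
Conditions: (−)‑Ipc2BH [from (+)‑α‑pinene], THF, −10 °C → rt; then NaBO3·4H2O, THF/H2O
Reagents that add atoms: sodium perborate (delivers the oxygen; active oxidant equivalent to H2O2, OO)
Why: Hydroboration–oxidation; the bulky borane reacts only with the 1,1‑disubstituted alkene, and C15 (R) is set by approach anti to C1 in the A(1,3)‑minimised rotamer, reinforced by the chiral borane (chosen by analogy with 2‑methyl‑1‑alkenes; the matched enantiomer must be confirmed experimentally).

**Step 21**
Reactants: 23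
Product: 24 4‑deoxyasbestinin A
Conditions: Tf2O, 2,6‑lutidine, CH2Cl2, −78 → 0 °C
Reagents that add atoms: none
Why: Selective triflation of the primary C16‑OH and intramolecular Williamson‑type displacement by the tertiary C3‑OH (7‑exo‑tet) closes the oxepane without touching any stereocentre.

---

**Compound list**
1 | geraniol | CC(C)=CCC/C(C)=C/CO | starting material
2 | (2S,3S)‑2,3‑epoxygeraniol | OC[C@@H]1O[C@@]1(C)CCC=C(C)C | intermediate
3 | (2R,3S)‑2‑(iodomethyl)‑3‑methyl‑3‑(4‑methylpent‑3‑enyl)oxirane | IC[C@@H]1O[C@@]1(C)CCC=C(C)C | intermediate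
4 | (S)‑linalool | C=C[C@@](C)(O)CCC=C(C)C | intermediate
5 | (S)‑linalool TBS ether | C=C[C@@](C)(O[Si](C)(C)C(C)(C)C)CCC=C(C)C | intermediate
6 | (3S,6S)‑6,7‑epoxy‑linalool TBS ether | C=C[C@@](C)(O[Si](C)(C)C(C)(C)C)CC[C@@H]1OC1(C)C | intermediate
7 | (3S,6S)‑6‑(TBSO)‑2,6‑dimethylocta‑1,7‑dien‑3‑ol | C=C[C@@](C)(O[Si](C)(C)C(C)(C)C)CC[C@H](O)C(C)=C | intermediate
8 | methyl 2‑[(2S,3S,6S)‑3‑(TBSO)‑3‑methyl‑6‑isopropenyloxan‑2‑yl]acetate | COC(=O)C[C@@H]1O[C@H](C(C)=C)CC[C@]1(C)O[Si](C)(C)C(C)(C)C | intermediate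
9 | corresponding acetic acid | OC(=O)C[C@@H]1O[C@H](C(C)=C)CC[C@]1(C)O[Si](C)(C)C(C)(C)C | intermediate
10 | diazoketone | [N-]=[N+]=CC(=O)C[C@@H]1O[C@H](C(C)=C)CC[C@]1(C)O[Si](C)(C)C(C)(C)C | intermediate
11 | (1S,2S,5E,8S)‑2‑(TBSO)‑2,6‑dimethyl‑11‑oxabicyclo[6.2.1]undec‑5‑en‑9‑one | O=C1C[C@@H]2O[C@H]1C/C(C)=C/CC[C@]2(C)O[Si](C)(C)C(C)(C)C | intermediate
12 | enol triflate of 11 (C10–OTf, C1=C10) | O=S(=O)(OC1=C[C@@H]2O[C@H]1C/C(C)=C/CC[C@]2(C)O[Si](C)(C)C(C)(C)C)C(F)(F)F | intermediate
13 | allyl ethyl ether | C=CCOCC | starting material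
14 | (Z)‑1‑ethoxyprop‑1‑ene | CCO/C=C\C | intermediate
15 | bicyclic (Z)‑2‑ethoxy diene | CCO/C(=C\C)C1=C[C@@H]2O[C@H]1C/C(C)=C/CC[C@]2(C)O[Si](C)(C)C(C)(C)C | intermediate
16 | methyl vinyl ketone | CC(=O)C=C | starting material
17 | Diels–Alder enol ether, 14‑acetyl | CCOC1=C2[C@H]([C@@H](C[C@H]1C)C(C)=O)[C@@H]3O[C@H]2C/C(C)=C/CC[C@]3(C)O[Si](C)(C)C(C)(C)C | intermediate
18 | enol ether, 14‑isopropenyl | CCOC1=C2[C@H]([C@@H](C[C@H]1C)C(C)=C)[C@@H]3O[C@H]2C/C(C)=C/CC[C@]3(C)O[Si](C)(C)C(C)(C)C | intermediate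
19 | cis‑fused C11 ketone | O=C1[C@@H]2[C@H]([C@@H](C[C@H]1C)C(C)=C)[C@@H]3O[C@H]2C/C(C)=C/CC[C@]3(C)O[Si](C)(C)C(C)(C)C | intermediate
20 | 11‑alcohol, 3‑OTBS | O[C@H]1[C@@H]2[C@H]([C@@H](C[C@H]1C)C(C)=C)[C@@H]3O[C@H]2C/C(C)=C/CC[C@]3(C)O[Si](C)(C)C(C)(C)C | intermediate
21 | 3,11‑diol | O[C@H]1[C@@H]2[C@H]([C@@H](C[C@H]1C)C(C)=C)[C@@H]3O[C@H]2C/C(C)=C/CC[C@]3(C)O | intermediate
22 | 11‑butanoate, 3‑OH | CCCC(=O)O[C@H]1[C@@H]2[C@H]([C@@H](C[C@H]1C)C(C)=C)[C@@H]3O[C@H]2C/C(C)=C/CC[C@]3(C)O | intermediate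
23 | 16‑hydroxy‑11‑butanoate (15R), 3‑OH | CCCC(=O)O[C@H]1[C@@H]2[C@H]([C@@H](C[C@H]1C)[C@@H](C)CO)[C@@H]3O[C@H]2C/C(C)=C/CC[C@]3(C)O | intermediate
24 | 4‑deoxyasbestinin A | CCCC(=O)O[C@H]1[C@@H]2[C@@H]3[C@@H](C[C@H]1C)[C@@H](C)CO[C@@]1(C)CC/C=C(\C)C[C@@H]2O[C@@H]31 | target

---

**Totals:** 21 steps; longest linear sequence 20 steps (geraniol → target; step 12 is a one‑step side branch).

**Three steps most likely to fail, with fallbacks that change the approach**
1. **Step 20 (C15 by hydroboration).** Facial selectivity on the isopropenyl group is the least predictable stereochemical event, and the matched borane enantiomer is an inference. Fallback: convert the C15 methyl ketone of 17 into the 2‑substituted acrylate (kinetic enol triflate, then Pd/CO/MeOH), set C15 by catalyst‑controlled asymmetric hydrogenation, and reduce the ester to the C16 alcohol.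
2. **Step 7 (Pd alkoxycarbonylative cyclisation).** Possible problems are the neopentyl‑type alkene, the allylic alcohol nucleophile and the second alkene under PdCl2/CuCl2. Fallback: build the same tetrahydropyran by SmI2 ketyl–β‑alkoxyacrylate reductive cyclisation of an aldehyde, then oxidation and MeMgCl addition to install the C3 carbinol; this sets C2/C3 by a different logic.
3. **Step 13 and its consequence in step 14 (methyl‑bearing diene and its Diels–Alder).** Possible problems are the α‑lithiation/Negishi coupling of the propenyl ether and the lower reactivity or regiocontrol of the more substituted diene. Fallback: Stille‑couple 12 with commercial tributyl(1‑ethoxyvinyl)tin, run the Diels–Alder on the unsubstituted diene, and introduce the C12 methyl after hydrolysis by ketone enolate methylation followed by kinetic protonation of the re‑formed enolate from the convex face.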